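**Plan**

- Ring numbering: cyclobutane C1 and C3 carry the 3,4-dimethoxyphenyl groups, C2 and C4 the imide carbonyls. The retrosynthesis cuts, in this order: both imide N–C(O) bonds, the exocyclic C2–C(O) bond (back to a C2–B bond), ring bond C3–C4, the styrene C=C bond and the C1–C4 bond.
- Enabling feature: ring bond C3–C4 joins a benzylic, aryl-bearing carbon to a carbon whose substituent is trans to that aryl group, and C2 between the two aryl-bearing carbons carries the other carbonyl. C3 can therefore be the benzylic carbon–copper end of a borylated styrene, C4 a secondary sulfonate electrophile, and C2 receives boron in the same event.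
- Forward: the chain is joined first (C1–C4 by allylboration, then the styrene by cross-metathesis). The cyclobutane is the only ring formed and closes in step 5. Boron is then exchanged for carbon, both arms are oxidised to acids and the two preformed lactam rings are attached last, one per carboxyl group.
- Stereochemistry: the anti C1/C4 pair comes from a chair allylboration with an E-allylboronate. C2 and C3 come from syn Cu–B addition to the E-alkene on the face away from the C1 aryl group. C4 is inverted in the ring closure, and the boron-to-carbon shift retains C2.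
- The target has a centre of inversion (α-truxillic type, achiral), so no absolute control is needed.

Key step: step 5

Remark: because the target is centrosymmetric, all chiral intermediates are made as racemates and drawn as one enantiomer; the ring locants C1–C4 defined above are used for every cyclobutane.

**Route**

Step 1
Reactants: 1 (E)-3-(3,4-dimethoxyphenyl)prop-2-en-1-ol; 2 bis(pinacolato)diboron
Product: 3 (E)-2-[3-(3,4-dimethoxyphenyl)prop-2-en-1-yl]-4,4,5,5-tetramethyl-1,3,2-dioxaborolane
Conditions: [Pd(MeCN)4](BF4)2 (5 mol %), DMSO–MeOH (1:1), 40 °C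
Reagents that add atoms: none
Why: Palladium-catalysed borylation of an allylic alcohol through an η3-allylpalladium intermediate, which places boron on the unhindered terminus and keeps the conjugated E-alkene, as is usual for cinnamyl alcohols.

Step 2
Reactants: 3 (E)-cinnamyl-type pinacol boronate; 4 2-(benzyloxy)acetaldehyde
Product: 6 anti-(2S*,3R*)-1-(benzyloxy)-3-(3,4-dimethoxyphenyl)pent-4-en-2-ol (racemic), via O-pinacolboryl ether 5 (not isolated)
Conditions: toluene, rt; then aqueous NaHCO3 work-up
Reagents that add atoms: none
Why: Allylboration through a closed chair (Zimmerman–Traxler) transition state with the aldehyde substituent equatorial, so that the E geometry of the boronate becomes the anti relationship of the aryl-bearing carbon and the carbinol carbon; the O–B bond is hydrolysed on work-up.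

Step 3
Reactants: 6 anti homoallylic alcohol; 7 3,4-dimethoxystyrene
Product: 8 anti-(2S*,3R*,4E)-1-(benzyloxy)-3,5-bis(3,4-dimethoxyphenyl)pent-4-en-2-ol
Conditions: second-generation Hoveyda–Grubbs catalyst RuCl2(H2IMes)(=CH–C6H4-2-O-i-Pr) (5 mol %), 7 (3 equiv), CH2Cl2, 40 °C
Reagents that add atoms: none
Why: Olefin cross-metathesis of a terminal alkene with an excess of a styrene, driven by loss of the small alkene and expected to give the E-styrene under thermodynamic control without touching the alcohol or the two stereocentres.

Step 4
Reactants: 8 anti (E)-diaryl pentenol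
Product: 9 anti-(2S*,3R*,4E)-1-(benzyloxy)-3,5-bis(3,4-dimethoxyphenyl)pent-4-en-2-yl methanesulfonate
Conditions: MsCl, Et3N, CH2Cl2, 0 °C
Reagents that add atoms: methanesulfonyl chloride, CS(=O)(=O)Cl
Why: Standard mesylation of a secondary alcohol through sulfene, with the configuration kept because the C–O bond is not broken; the product is used without storage.

Step 5
Reactants: 9 anti (E)-mesylate; 2 bis(pinacolato)diboron
Product: 10 pinacol [4-(benzyloxymethyl)-1,3-bis(3,4-dimethoxyphenyl)cyclobutan-2-yl]boronate, with the C1 aryl group and the C4 CH2OBn group on one face and the C2 boron and the C3 aryl group on the other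
Conditions: CuCl (10 mol %), dppp (10 mol %), 2 (1.3 equiv), KOt-Bu (1.2 equiv, added last as THF solution), THF, rt
Reagents that add atoms: none
Why: A ligated boryl copper species formed from CuCl, KOt-Bu and 2 adds syn across the E-styrene with copper on the benzylic carbon (ring C3) and boron on its neighbour (ring C2), and the benzylic C–Cu bond then displaces the secondary mesylate at ring C4 intramolecularly with retention at C3 and inversion at C4, after which KOt-Bu returns the copper alkoxide. The closest known reaction type is the copper-catalysed borylative cyclisation of aryl- or silyl-substituted homoallylic sulfonates to 2-substituted cyclobutylboronates, applied here to a secondary, α-branched mesylate. The cyclobutane closes in the 4-exo-tet mode through the new C3–C4 bond. The two new stereocentres C2 and C3 are fixed relative to each other by the syn addition to the E-alkene (boron cis to the C3 aryl group) and relative to C1 by the allylic stereocentre: in the conformer with the C1–C4 bond near the alkene plane, the only one that can close, the C1 aryl group shields one face and boron enters trans to it, while inversion at C4 turns the anti aryl/mesylate pair into the cis C1-aryl/C4-CH2OBn pair. The step needs benzylic regiochemistry of cupration, attack on the face away from the C1 aryl group, and substitution instead of elimination at the mesylate; the aryl group on the alkene secures the first, the fact that the other adduct could only close to an all-cis ring should protect the diastereomeric purity of the product, and adding the alkoxide last to the diboron-containing mixture keeps the free base low.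

Step 6
Reactants: 10 cyclobutyl pinacol boronate
Product: 13 [4-(benzyloxymethyl)-1,3-bis(3,4-dimethoxyphenyl)cyclobutan-2-yl]methanol (configuration as in 10), via lithium chloromethyl boronate complex 11 (not isolated), via homologated pinacol boronate 12 (not isolated)
Conditions: BrCH2Cl (3 equiv), n-BuLi (2.5 equiv), THF, −78 °C to rt; then NaOH, H2O2, H2O, 0 °C to rt
Reagents that add atoms: bromochloromethane, ClCBr; hydrogen peroxide, OO
Why: Matteson homologation, in which chloromethyllithium made in situ adds to boron and the cyclobutyl group shifts from boron to carbon with retention while chloride leaves, followed by alkaline peroxide oxidation of the new primary C–B bond to C–OH.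

Step 7
Reactants: 13 mono-benzylated diol
Product: 14 [2,4-bis(3,4-dimethoxyphenyl)cyclobutane-1,3-diyl]dimethanol (centrosymmetric; each CH2OH cis to one aryl neighbour and trans to the other, the two CH2OH groups trans to each other)
Conditions: H2 (1 atm), Pd/C (palladium on carbon), EtOAc–MeOH, rt
Reagents that add atoms: none
Why: Hydrogenolysis of a benzyl ether over palladium, under which the methoxyarenes, the cyclobutane and the free alcohol are inert and no alkene is present.

Step 8
Reactants: 14 diol
Product: 15 2,4-bis(3,4-dimethoxyphenyl)cyclobutane-1,3-dicarboxylic acid (α-truxillic configuration, centrosymmetric)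
Conditions: TEMPO (20 mol %), PhI(OAc)2 (4.4 equiv), MeCN–H2O (1:1), rt
Reagents that add atoms: water, O
Why: Nitroxyl-catalysed oxidation of primary alcohols (TEMPO with PhI(OAc)2 in aqueous acetonitrile) through the aldehyde hydrates to the acids under near-neutral conditions that should leave the α-stereocentres alone, the trans-1,3 arrangement excluding lactol or lactone formation.

Step 9
Reactants: 15 diacid; 16 5,6-dihydropyridin-2(1H)-one (two equivalents, one for each carboxyl group)
Product: 19 CNP0199212.1 [1,1'-{[2,4-bis(3,4-dimethoxyphenyl)cyclobutane-1,3-diyl]dicarbonyl}bis(5,6-dihydropyridin-2(1H)-one) in the α-truxillic configuration], via bis(acid chloride) 17 (not isolated), via lithium lactamate 18 (not isolated)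
Conditions: (COCl)2, DMF (cat.), CH2Cl2, 0 °C to rt, evaporate; separately 16 (2.2 equiv), LiN(SiMe3)2 (2.1 equiv), THF, −78 °C; then add the acid chloride, −78 to −40 °C
Reagents that add atoms: 5,6-dihydropyridin-2(1H)-one (second equivalent of 16), O=C1C=CCCN1
Why: Double acid chloride formation with oxalyl chloride and DMF followed by N-acylation of two molecules of the preformed lithium lactamate, one at each acid chloride group, the usual way to N-acyl dihydropyridinones, run cold and without amine base so that ketene-mediated epimerisation of the α-stereocentres is avoided.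

**Compound list**

1 | (E)-3-(3,4-dimethoxyphenyl)prop-2-en-1-ol | COc1ccc(/C=C/CO)cc1OC | starting material
2 | bis(pinacolato)diboron | CC1(C)OB(OC1(C)C)B1OC(C)(C)C(C)(C)O1 | starting material
3 | (E)-2-[3-(3,4-dimethoxyphenyl)prop-2-en-1-yl]-4,4,5,5-tetramethyl-1,3,2-dioxaborolane | COc1ccc(/C=C/CB2OC(C)(C)C(C)(C)O2)cc1OC | intermediate
4 | 2-(benzyloxy)acetaldehyde | O=CCOCc1ccccc1 | starting material
5 | O-pinacolboryl ether of 6 (formed in situ), 2-{[(2S*,3R*)-1-(benzyloxy)-3-(3,4-dimethoxyphenyl)pent-4-en-2-yl]oxy}-4,4,5,5-tetramethyl-1,3,2-dioxaborolane | C=C[C@H](c1ccc(OC)c(OC)c1)[C@H](OB1OC(C)(C)C(C)(C)O1)COCc1ccccc1 | intermediate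
6 | anti-(2S*,3R*)-1-(benzyloxy)-3-(3,4-dimethoxyphenyl)pent-4-en-2-ol | C=C[C@H](c1ccc(OC)c(OC)c1)[C@H](O)COCc1ccccc1 | intermediate
7 | 3,4-dimethoxystyrene (4-ethenyl-1,2-dimethoxybenzene) | C=Cc1ccc(OC)c(OC)c1 | starting material
8 | anti-(2S*,3R*,4E)-1-(benzyloxy)-3,5-bis(3,4-dimethoxyphenyl)pent-4-en-2-ol | COc1ccc(/C=C/[C@H](c2ccc(OC)c(OC)c2)[C@H](O)COCc2ccccc2)cc1OC | intermediate
9 | anti-(2S*,3R*,4E)-1-(benzyloxy)-3,5-bis(3,4-dimethoxyphenyl)pent-4-en-2-yl methanesulfonate | COc1ccc(/C=C/[C@H](c2ccc(OC)c(OC)c2)[C@H](OS(C)(=O)=O)COCc2ccccc2)cc1OC | intermediate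
10 | pinacol [4-(benzyloxymethyl)-1,3-bis(3,4-dimethoxyphenyl)cyclobutan-2-yl]boronate; C1-aryl and C4-CH2OBn on one face, C2-boron and C3-aryl on the other | COc1ccc([C@H]2[C@H](B3OC(C)(C)C(C)(C)O3)[C@H](c3ccc(OC)c(OC)c3)[C@H]2COCc2ccccc2)cc1OC | intermediate
11 | lithium chloromethyl boronate complex of 10 (formed in situ) | [Li+].COc1ccc([C@H]2[C@H]([B-]3(CCl)OC(C)(C)C(C)(C)O3)[C@H](c3ccc(OC)c(OC)c3)[C@H]2COCc2ccccc2)cc1OC | intermediate
12 | pinacol {[4-(benzyloxymethyl)-1,3-bis(3,4-dimethoxyphenyl)cyclobutan-2-yl]methyl}boronate (formed in situ; ring configuration as in 10) | COc1ccc([C@H]2[C@H](CB3OC(C)(C)C(C)(C)O3)[C@H](c3ccc(OC)c(OC)c3)[C@H]2COCc2ccccc2)cc1OC | intermediate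
13 | [4-(benzyloxymethyl)-1,3-bis(3,4-dimethoxyphenyl)cyclobutan-2-yl]methanol (ring configuration as in 10) | COc1ccc([C@H]2[C@H](CO)[C@H](c3ccc(OC)c(OC)c3)[C@H]2COCc2ccccc2)cc1OC | intermediate
14 | [2,4-bis(3,4-dimethoxyphenyl)cyclobutane-1,3-diyl]dimethanol, α-truxillic-type configuration | COc1ccc([C@H]2[C@H](CO)[C@H](c3ccc(OC)c(OC)c3)[C@H]2CO)cc1OC | intermediate
15 | 2,4-bis(3,4-dimethoxyphenyl)cyclobutane-1,3-dicarboxylic acid, α-truxillic configuration | COc1ccc([C@H]2[C@H](C(=O)O)[C@H](c3ccc(OC)c(OC)c3)[C@H]2C(=O)O)cc1OC | intermediate
16 | 5,6-dihydropyridin-2(1H)-one | O=C1C=CCCN1 | starting material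
17 | 2,4-bis(3,4-dimethoxyphenyl)cyclobutane-1,3-dicarbonyl dichloride, α-truxillic configuration (formed in situ) | COc1ccc([C@H]2[C@H](C(=O)Cl)[C@H](c3ccc(OC)c(OC)c3)[C@H]2C(=O)Cl)cc1OC | intermediate
18 | lithium salt of 5,6-dihydropyridin-2(1H)-one (formed in situ) | O=C1C=CCC[N-]1.[Li+] | intermediate
19 | CNP0199212.1, 1,1'-{[2,4-bis(3,4-dimethoxyphenyl)cyclobutane-1,3-diyl]dicarbonyl}bis(5,6-dihydropyridin-2(1H)-one), α-truxillic configuration | COc1ccc([C@H]2[C@H](C(=O)N3CCC=CC3=O)[C@H](c3ccc(OC)c(OC)c3)[C@H]2C(=O)N2CCC=CC2=O)cc1OC | target

**Count and risks**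

Total steps: 9. Longest linear sequence: 9 steps, from compound 1.

Steps most likely to fail:

1. Step 5. Three processes threaten it:
 - The alkoxide may eliminate the secondary mesylate toward the conjugated diene, since the neighbouring C–H is both benzylic and allylic.
 - Boryl copper may add with poor facial selectivity; the wrong adduct cannot ring-close and would tie up copper or end as an open-chain by-product.
 - Borylcupration of the electron-rich, branched styrene may be slow.

 Fallback: the ring would be made photochemically instead, setting out from alcohol 1 and coming back at diacid 15. Oxidation of 1 with MnO2 in CH2Cl2 would give (E)-3-(3,4-dimethoxyphenyl)prop-2-enal F1. Pinnick oxidation (NaClO2, NaH2PO4, 2-methyl-2-butene, t-BuOH–H2O) would give (E)-3-(3,4-dimethoxyphenyl)prop-2-enoic acid F2. Irradiation (λ > 300 nm) of crystalline F2 in a form with head-to-tail stacked molecules, a topochemical [2+2] photodimerisation, should give 15, which enters step 9.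

2. Step 6. The short-lived carbenoid may decompose before it is captured by a boron atom that sits between two substituted ring carbons, leaving unhomologated boronate that is then oxidised to the cyclobutanol.

 Fallback: a stable carbon nucleophile replaces the carbenoid, setting out from boronate 10 and coming back at alcohol 13. Zweifel olefination (vinylmagnesium bromide, THF, −78 °C; then I2; then NaOMe, MeOH) should give, with retention at C2, 4-(benzyloxymethyl)-1,3-bis(3,4-dimethoxyphenyl)-2-vinylcyclobutane F3. Lemieux–Johnson cleavage (OsO4 cat., NaIO4, 2,6-lutidine, dioxane–H2O) would give 4-(benzyloxymethyl)-1,3-bis(3,4-dimethoxyphenyl)cyclobutane-2-carbaldehyde F4, which is reduced at once with NaBH4 in MeOH to 13.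

3. Step 3. Turnover at the branched allylic position may be slow, the styrene may be consumed by self-metathesis, and ruthenium hydride species may shift the double bond into conjugation with the allylic aryl group.

 Fallback: the aryl group would be attached by palladium chemistry instead of metathesis, setting out from alkene 6 and coming back at alcohol 8. Heck–Mizoroki arylation of 6 with 4-iodo-1,2-dimethoxybenzene under Jeffery conditions (Pd(OAc)2, n-Bu4NCl, NaHCO3, DMF, 60 °C) should give 8 directly, with β-hydride elimination toward the new benzylic CH2 forming the E-styrene. This detour passes through no new compound (F0).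

**Further compounds**

F1 | step 5 | (E)-3-(3,4-dimethoxyphenyl)prop-2-enal | COc1ccc(/C=C/C=O)cc1OC
F2 | step 5 | (E)-3-(3,4-dimethoxyphenyl)prop-2-enoic acid | COc1ccc(/C=C/C(=O)O)cc1OC
F3 | step 6 | 4-(benzyloxymethyl)-1,3-bis(3,4-dimethoxyphenyl)-2-vinylcyclobutane (ring configuration as in 10) | COc1ccc([C@H]2[C@H](C=C)[C@H](c3ccc(OC)c(OC)c3)[C@H]2COCc2ccccc2)cc1OC
F4 | step 6 | 4-(benzyloxymethyl)-1,3-bis(3,4-dimethoxyphenyl)cyclobutane-2-carbaldehyde (ring configuration as in 10) | COc1ccc([C@H]2[C@H](C=O)[C@H](c3ccc(OC)c(OC)c3)[C@H]2COCc2ccccc2)cc1OC
F0 | step 3 | none | none
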